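**Retrosynthetic overview**

- Labdane numbering is used (unit A unprimed, unit B primed; ring C = C14, C15, C15′, C14′, C13′, C12′). The last skeletal bond made is C13–C14, between the side-chain alkene of unit A and ring C, from a C18 alkyne (fragment 1) and a C22 γ-bromo enone (fragment 2).
- Enabling feature: in ring C the C13′=C14′ alkene with its allylic C12′–H is the reductive 1,3-transposition image of a C14′ ketone conjugated with C12′=C13′. In that enone C14 is the γ-carbon, so both C14 bromide epimers give one delocalised radical that a chiral nickel catalyst can alkenylate stereoconvergently.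
- After the union C14 relays its configuration to C12′: catalyst-controlled 1,2-reduction of the C14′ ketone, then Mitsunobu/diazene retro-ene delivers H to C12′ and forms C13′=C14′.
- Both fragments come from one C16 aldehyde obtained by oxidative opening of the isopropyl-bearing ring of abietic acid, which supplies C4, C5, C9, C10 and the C18 oxygen of both decalins.
- Ring order: no carbocycle is built. Rings A and B of each half are carried from abietic acid; ring C is bought as 3-ethoxy-2-methylcyclohex-2-en-1-one, attached to unit B (step 12) and then joined to unit A (step 15).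

Key step: step 15

Remark: abietic acid is taken as the commercial chiral-pool material; its A/B rings have the C4, C5, C9, C10 configuration and equatorial C18 oxygen that the stereodescriptors of the target require. TBDPS = tert-butyldiphenylsilyl, NBSH = 2-nitrobenzenesulfonohydrazide.

**Route**

Step 1
Reactants: 1 (−)-abietic acid
Product: 2 abietinol (abieta-7,13-dien-18-ol)
Conditions: LiAlH4, THF, 0 °C → reflux; aqueous work-up
Reagents that add atoms: none
Why: LiAlH4 reduction of the carboxylic acid to the primary alcohol is chemoselective over the unactivated diene and leaves the four chiral-pool stereocentres (C4, C5, C9, C10) untouched.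

Step 2
Reactants: 2 abietinol
Product: 3 18-O-TBDPS-abietinol
Conditions: TBDPSCl, imidazole, DMF, rt
Reagents that add atoms: tert-butyl(chloro)diphenylsilane, CC(C)(C)[Si](Cl)(c1ccccc1)c1ccccc1
Why: Standard silylation of a primary alcohol; the TBDPS ether is chosen because it must survive organolithiums, aqueous acid and Mitsunobu conditions until step 18.

Step 3
Reactants: 3 18-O-TBDPS-abietinol
Product: 5 keto enal 18-(TBDPS-oxy)-13-oxo-13,14-seco-abiet-7-en-14-al, via 13,14-diol 4 (not isolated)
Conditions: OsO4 (2 mol %), N-methylmorpholine N-oxide, acetone–H2O, 0 °C; then NaIO4, THF–H2O, rt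
Reagents that add atoms: N-methylmorpholine N-oxide, C[N+]1([O-])CCOCC1 (oxygen relayed by osmium tetroxide, O=[Os](=O)(=O)=O); water, O
Why: Catalytic dihydroxylation (Upjohn type) should take the C13=C14 end of the heteroannular diene, and periodate glycol cleavage then opens the ring to the C13 isopropyl ketone and a C14 enal whose conjugation deactivates C7=C8 toward further oxidation; no stereocentre is formed.

Step 4
Reactants: 5 keto enal
Product: 6 allylic alcohol 14-hydroxy-18-(TBDPS-oxy)-13,14-seco-abiet-7-en-13-one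
Conditions: LiAlH(OtBu)3, THF, −78 → −30 °C
Reagents that add atoms: none
Why: The bulky, mild hydride LiAlH(OtBu)3 reduces aldehydes much faster than hindered dialkyl ketones and attacks the enal in a 1,2 sense, so only C14 is reduced.

Step 5
Reactants: 6 allylic alcohol
Product: 8 exo-methylene ketone 18-(TBDPS-oxy)-13,14-seco-abiet-8(14)-en-13-one, via allylic diazene 7 (not isolated)
Conditions: PPh3, diethyl azodicarboxylate, NBSH, THF, −30 °C → rt
Reagents that add atoms: none
Why: Mitsunobu displacement of the primary allylic alcohol by the sulfonohydrazide, loss of sulfinic acid and retro-ene extrusion of N2 from the allylic diazene (reductive 1,3-transposition) move hydrogen to C7 and the double bond to the exocyclic position, which is C8(17) of the target decalins; no stereocentre is formed.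

Step 6
Reactants: 8 exo-methylene ketone
Product: 10 α-ketol 12-hydroxy-18-(TBDPS-oxy)-13,14-seco-abiet-8(14)-en-13-one (C12 epimers), via potassium enolate 9 (not isolated)
Conditions: KN(SiMe3)2, THF, −78 °C; then 3-phenyl-2-(phenylsulfonyl)oxaziridine, −78 °C; NH4Cl quench
Reagents that add atoms: 3-phenyl-2-(phenylsulfonyl)oxaziridine, O=S(=O)(c1ccccc1)N1OC1c1ccccc1
Why: Kinetic deprotonation occurs at the less substituted α-carbon C12 rather than at the isopropyl methine, and the enolate is oxidised by the N-sulfonyloxaziridine (enolate α-hydroxylation); the C12 configuration is irrelevant because this carbon becomes the aldehyde.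

Step 7
Reactants: 10 α-ketol
Product: 11 aldehyde (4R,5R,9S,10R)-18-(TBDPS-oxy)-13,14,15,16-tetranorlabd-8(17)-en-12-al
Conditions: Pb(OAc)4, MeOH–benzene, 0 °C
Reagents that add atoms: none
Why: Lead tetraacetate cleaves α-ketols between the carbinol and carbonyl carbons (Criegee-type glycol cleavage), releasing C12 as the aldehyde and the isobutyryl unit as its methyl ester, while the exocyclic alkene is inert at 0 °C.

Step 8
Reactants: 11 aldehyde
Product: 12 dibromoalkene 13,13-dibromo-18-(TBDPS-oxy)-14,15,16-trinorlabda-8(17),12-diene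
Conditions: CBr4, PPh3, CH2Cl2, 0 °C
Reagents that add atoms: carbon tetrabromide, BrC(Br)(Br)Br
Why: First stage of the Corey–Fuchs alkyne synthesis: the dibromomethylene ylide olefinates the unhindered aldehyde, adding C13.

Step 9
Reactants: 12 dibromoalkene
Product: 14 alkyne (fragment 1) (4R,5R,9S,10R)-18-(TBDPS-oxy)-14,15-dinorlabd-8(17)-en-12-yne, via lithium acetylide 13 (not isolated)
Conditions: n-BuLi (2.2 equiv), THF, −78 °C; then MeI, −78 °C → rt
Reagents that add atoms: iodomethane, CI
Why: Second Corey–Fuchs stage: bromine–lithium exchange, 1,2-shift and deprotonation give the lithium acetylide, which is C-methylated by MeI to install C16 and complete fragment 1.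

Step 10
Reactants: 11 aldehyde
Product: 15 acid (4R,5R,9S,10R)-18-(TBDPS-oxy)-13,14,15,16-tetranorlabd-8(17)-en-12-oic acid
Conditions: NaClO2, NaH2PO4, 2-methylbut-2-ene, t-BuOH–H2O, rt
Reagents that add atoms: sodium chlorite, [Na+].[O-]Cl=O
Why: Pinnick oxidation converts the aldehyde into the acid under mildly acidic conditions, the alkene scavenger protecting the exocyclic methylene from HOCl.

Step 11
Reactants: 15 acid
Product: 18 iodide (4R,5R,9S,10S)-11-iodo-18-(TBDPS-oxy)-12,13,14,15,16-pentanorlabd-8(17)-ene, via acid chloride 16 (not isolated), via Barton ester 17 (not isolated)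
Conditions: (COCl)2, DMF (cat.), CH2Cl2, 0 °C → rt; then sodium 1-oxidopyridine-2(1H)-thione (C5H4NNaOS), DMAP (cat.), CHI3, toluene, 80 °C, visible light
Reagents that add atoms: iodoform, IC(I)I
Why: Barton decarboxylative iodination: the thiohydroxamate ester fragments to the primary C11 radical, which abstracts iodine from iodoform faster than it can add to the hindered exocyclic alkene, shortening the chain by C12.

Step 12
Reactants: 18 iodide; 19 3-ethoxy-2-methylcyclohex-2-en-1-one
Product: 22 enone 2-methyl-3-{[(4R,5R,9S,10R)-18-(TBDPS-oxy)-12,13,14,15,16-pentanorlabd-8(17)-en-11-yl]}cyclohex-2-en-1-one (ring C with C14′=O and C12′=C13′), via alkyllithium 20 (not isolated), via lithium alkoxide 21 (not isolated)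
Conditions: t-BuLi (2.1 equiv), Et2O–pentane, −78 °C; then 19, THF, −78 → 0 °C; then 1 M aq. HCl, 0 °C
Reagents that add atoms: water, O
Why: Iodine–lithium exchange gives a primary alkyllithium that adds 1,2 to the vinylogous ester, and acid hydrolysis with loss of ethanol transposes the carbonyl (Stork–Danheiser sequence), so that C11′ ends on the β-carbon C12′ of a 2-methylcyclohexenone; no stereocentre is formed.

Step 13
Reactants: 22 enone
Product: 23 silyl dienol ether (C14′-O-TBS, C13′=C14′ and C12′=C14 diene)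
Conditions: t-BuMe2SiOTf, Et3N, CH2Cl2, 0 °C → rt
Reagents that add atoms: tert-butyldimethylsilyl trifluoromethanesulfonate, CC(C)(C)[Si](C)(C)OS(=O)(=O)C(F)(F)F
Why: Soft enolisation under equilibrating conditions (silyl triflate and amine) gives the through-conjugated dienol ether by γ-deprotonation at the ring CH2 (C14), as known for 3-alkylcyclohexenones and steroidal enones, in preference to the hindered exocyclic C11′.

Step 14
Reactants: 23 silyl dienol ether
Product: 24 γ-bromo enone (fragment 2), 14-bromo derivative of 22 as both C14 epimers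
Conditions: N-bromosuccinimide, NaHCO3, THF, −78 °C; used crude
Reagents that add atoms: N-bromosuccinimide, O=C1CCC(=O)N1Br
Why: Silyl dienol ethers are brominated by NBS at the γ-terminus (here C14, the α-carbon C13′ being fully substituted), restoring the enone; the C14 configuration is uncontrolled and need not be, since step 15 is stereoconvergent.

Step 15
Reactants: 14 alkyne (fragment 1); 24 γ-bromo enone (fragment 2)
Product: 27 coupled enone (12E,14R)-bis-TBDPS ether with C14′=O and C12′=C13′ (C14 arranged in space as in the target), via alkenylzirconocene 25 (not isolated), via alkenylzinc 26 (not isolated)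
Conditions: 14, Cp2Zr(H)Cl (1.3 equiv), THF, 40 °C; ZnCl2, THF, 0 °C; then 24, NiCl2(dme) (10 mol %), (S,S)-iPr-pybox [2,6-bis((4S)-4-isopropyl-4,5-dihydrooxazol-2-yl)pyridine] (13 mol %), DMA–THF, −10 °C (ligand antipode if the sense of induction is opposite)
Reagents that add atoms: none
Why: Proposed new method: syn-hydrozirconation of the 2-alkyne (zirconium on the methyl-bearing C13 after equilibration) and zirconium-to-zinc exchange give the (E)-alkenylzinc 26, while the nickel–pybox catalyst abstracts bromine from either C14 epimer of 24 to give one planar vinylogous α-keto radical (C14–C12′–C13′–C14′=O) that is captured by the alkenylnickel species and reductively eliminated at C14, so that both epimers converge on one configuration. The closest known reactions are the nickel/pybox Negishi couplings of racemic secondary allylic chlorides with organozincs and the nickel/bis(oxazoline) couplings of racemic α-bromo ketones with alkenylzirconium reagents; the extension to a cyclic γ-bromo enone with a trisubstituted alkenyl nucleophile is new. The step closes no ring. The new stereocentre C14 is set by the chiral ligand (catalyst control), the decalin stereocentres being four or more bonds away. The step needs γ- over α-selectivity and retention of the (E)-alkene: the α-terminus C13′ is fully substituted by its methyl group and γ-coupling keeps the enone conjugation, and alkenyl transfer from zirconium through zinc to nickel is stereoretentive. β-Hydride loss toward a phenol is the main competing path and should be suppressed by the tridentate ligand at low temperature.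

Step 16
Reactants: 27 coupled enone
Product: 28 allylic alcohol (14R,14′R), hydroxyl at C14′ cis to the C14 substituent
Conditions: (S)-2-methyl-CBS-oxazaborolidine (0.5 equiv), catecholborane, toluene, −78 °C; aq. NaOH work-up
Reagents that add atoms: none
Why: Corey–Bakshi–Shibata reduction with catecholborane (which does not hydroborate the alkenes at −78 °C) is 1,2-selective, and the oxazaborolidine, reading the α-methyl-substituted alkene side as the large group, should deliver hydride to the face that places the C14′ hydroxyl cis to the C14 substituent, independent of the remote decalins.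

Step 17
Reactants: 28 allylic alcohol
Product: 30 bis-TBDPS ether of the target (12E,14S,12′S), via allylic diazene 29 (not isolated)
Conditions: PPh3, diethyl azodicarboxylate, NBSH, THF, −30 °C → rt
Reagents that add atoms: none
Why: Mitsunobu displacement with inversion puts the sulfonylhydrazine, and after loss of sulfinic acid the diazene, on the face of C14′ opposite to the C14 substituent, and the suprafacial retro-ene loss of N2 (allylic diazene rearrangement) delivers hydrogen to C12′ on that same face while forming C13′=C14′, so that the C11′ methylene ends cis to the C13–C14 bond.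

Step 18
Reactants: 30 bis-TBDPS ether
Product: 31 target CNP0194625.1
Conditions: Bu4NF, THF, 50 °C
Reagents that add atoms: none
Why: Fluoride cleaves both neopentyl TBDPS ethers (silyl ether deprotection) without affecting the four alkenes or any stereocentre.

**Compound list**

1 | (−)-abietic acid | CC(C)C1=CC2=CC[C@H]3[C@](C)(C(=O)O)CCC[C@]3(C)[C@H]2CC1 | starting material
2 | abietinol (abieta-7,13-dien-18-ol) | CC(C)C1=CC2=CC[C@H]3[C@](C)(CO)CCC[C@]3(C)[C@H]2CC1 | intermediate
3 | 18-O-TBDPS-abietinol | CC(C)C1=CC2=CC[C@H]3[C@](C)(CO[Si](c4ccccc4)(c4ccccc4)C(C)(C)C)CCC[C@]3(C)[C@H]2CC1 | intermediate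
4 | 18-(TBDPS-oxy)abiet-7-ene-13,14-diol (cis-diol, C13/C14 configuration not needed) | CC(C)C1(O)C(O)C2=CC[C@H]3[C@](C)(CO[Si](c4ccccc4)(c4ccccc4)C(C)(C)C)CCC[C@]3(C)[C@H]2CC1 | intermediate
5 | keto enal, 18-(TBDPS-oxy)-13-oxo-13,14-seco-abiet-7-en-14-al | O=CC1=CC[C@H]2[C@](C)(CO[Si](c3ccccc3)(c3ccccc3)C(C)(C)C)CCC[C@]2(C)[C@H]1CCC(=O)C(C)C | intermediate
6 | allylic alcohol, 14-hydroxy-18-(TBDPS-oxy)-13,14-seco-abiet-7-en-13-one | OCC1=CC[C@H]2[C@](C)(CO[Si](c3ccccc3)(c3ccccc3)C(C)(C)C)CCC[C@]2(C)[C@H]1CCC(=O)C(C)C | intermediate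
7 | allylic diazene at C14 | N=NCC1=CC[C@H]2[C@](C)(CO[Si](c3ccccc3)(c3ccccc3)C(C)(C)C)CCC[C@]2(C)[C@H]1CCC(=O)C(C)C | intermediate
8 | exo-methylene ketone, 18-(TBDPS-oxy)-13,14-seco-abiet-8(14)-en-13-one | C=C1CC[C@H]2[C@](C)(CO[Si](c3ccccc3)(c3ccccc3)C(C)(C)C)CCC[C@]2(C)[C@H]1CCC(=O)C(C)C | intermediate
9 | potassium C12=C13 enolate of 8 | C=C1CC[C@H]2[C@](C)(CO[Si](c3ccccc3)(c3ccccc3)C(C)(C)C)CCC[C@]2(C)[C@H]1CC=C(O[K])C(C)C | intermediate
10 | α-ketol, 12-hydroxy derivative of 8 (C12 epimers) | C=C1CC[C@H]2[C@](C)(CO[Si](c3ccccc3)(c3ccccc3)C(C)(C)C)CCC[C@]2(C)[C@H]1CC(O)C(=O)C(C)C | intermediate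
11 | aldehyde, (4R,5R,9S,10R)-18-(TBDPS-oxy)-13,14,15,16-tetranorlabd-8(17)-en-12-al | C=C1CC[C@H]2[C@](C)(CO[Si](c3ccccc3)(c3ccccc3)C(C)(C)C)CCC[C@]2(C)[C@H]1CC=O | intermediate
12 | dibromoalkene, 13,13-dibromo-18-(TBDPS-oxy)-14,15,16-trinorlabda-8(17),12-diene | C=C1CC[C@H]2[C@](C)(CO[Si](c3ccccc3)(c3ccccc3)C(C)(C)C)CCC[C@]2(C)[C@H]1CC=C(Br)Br | intermediate
13 | lithium acetylide (C12≡C13–Li) | C=C1CC[C@H]2[C@](C)(CO[Si](c3ccccc3)(c3ccccc3)C(C)(C)C)CCC[C@]2(C)[C@H]1CC#C[Li] | intermediate
14 | alkyne (fragment 1), (4R,5R,9S,10R)-18-(TBDPS-oxy)-14,15-dinorlabd-8(17)-en-12-yne | C=C1CC[C@H]2[C@](C)(CO[Si](c3ccccc3)(c3ccccc3)C(C)(C)C)CCC[C@]2(C)[C@H]1CC#CC | intermediate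
15 | acid, 18-(TBDPS-oxy)-13,14,15,16-tetranorlabd-8(17)-en-12-oic acid | C=C1CC[C@H]2[C@](C)(CO[Si](c3ccccc3)(c3ccccc3)C(C)(C)C)CCC[C@]2(C)[C@H]1CC(=O)O | intermediate
16 | acid chloride of 15 | C=C1CC[C@H]2[C@](C)(CO[Si](c3ccccc3)(c3ccccc3)C(C)(C)C)CCC[C@]2(C)[C@H]1CC(=O)Cl | intermediate
17 | Barton ester of 15 (2-thioxopyridin-1(2H)-yl ester) | C=C1CC[C@H]2[C@](C)(CO[Si](c3ccccc3)(c3ccccc3)C(C)(C)C)CCC[C@]2(C)[C@H]1CC(=O)On1ccccc1=S | intermediate
18 | iodide, (4R,5R,9S,10S)-11-iodo-18-(TBDPS-oxy)-12,13,14,15,16-pentanorlabd-8(17)-ene | C=C1CC[C@H]2[C@](C)(CO[Si](c3ccccc3)(c3ccccc3)C(C)(C)C)CCC[C@]2(C)[C@H]1CI | intermediate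
19 | 3-ethoxy-2-methylcyclohex-2-en-1-one | CCOC1=C(C)C(=O)CCC1 | starting material
20 | C11 alkyllithium from 18 | C=C1CC[C@H]2[C@](C)(CO[Si](c3ccccc3)(c3ccccc3)C(C)(C)C)CCC[C@]2(C)[C@H]1C[Li] | intermediate
21 | lithium alkoxide adduct of 20 and 19 | CCOC1=C(C)C(O[Li])(C[C@H]2C(=C)CC[C@H]3[C@](C)(CO[Si](c4ccccc4)(c4ccccc4)C(C)(C)C)CCC[C@]23C)CCC1 | intermediate
22 | enone, 2-methyl-3-(decalinylmethyl)cyclohex-2-en-1-one (C14′=O, C12′=C13′) | CC1=C(C[C@H]2C(=C)CC[C@H]3[C@](C)(CO[Si](c4ccccc4)(c4ccccc4)C(C)(C)C)CCC[C@]23C)CCCC1=O | intermediate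
23 | silyl dienol ether of 22 (C14′-O-TBS; C13′=C14′, C12′=C14) | CC1=C(O[Si](C)(C)C(C)(C)C)CCC=C1C[C@H]1C(=C)CC[C@H]2[C@](C)(CO[Si](c3ccccc3)(c3ccccc3)C(C)(C)C)CCC[C@]12C | intermediate
24 | γ-bromo enone (fragment 2), 14-bromo derivative of 22, both C14 epimers | CC1=C(C[C@H]2C(=C)CC[C@H]3[C@](C)(CO[Si](c4ccccc4)(c4ccccc4)C(C)(C)C)CCC[C@]23C)C(Br)CCC1=O | intermediate
25 | (E)-alkenylzirconocene chloride (Zr on C13) | C=C1CC[C@H]2[C@](C)(CO[Si](c3ccccc3)(c3ccccc3)C(C)(C)C)CCC[C@]2(C)[C@H]1C/C=C(\C)[Zr](Cl)(C1C=CC=C1)C1C=CC=C1 | intermediate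
26 | (E)-alkenylzinc chloride (Zn on C13) | C=C1CC[C@H]2[C@](C)(CO[Si](c3ccccc3)(c3ccccc3)C(C)(C)C)CCC[C@]2(C)[C@H]1C/C=C(\C)[Zn]Cl | intermediate
27 | coupled enone, (12E,14R) bis-TBDPS ether with C14′=O, C12′=C13′ | C=C1CC[C@H]2[C@](C)(CO[Si](c3ccccc3)(c3ccccc3)C(C)(C)C)CCC[C@]2(C)[C@H]1C/C=C(\C)[C@H]1CCC(=O)C(C)=C1C[C@H]1C(=C)CC[C@H]2[C@](C)(CO[Si](c3ccccc3)(c3ccccc3)C(C)(C)C)CCC[C@]12C | intermediate
28 | allylic alcohol (14R,14′R), OH cis to the C14 substituent | C=C1CC[C@H]2[C@](C)(CO[Si](c3ccccc3)(c3ccccc3)C(C)(C)C)CCC[C@]2(C)[C@H]1C/C=C(\C)[C@H]1CC[C@@H](O)C(C)=C1C[C@H]1C(=C)CC[C@H]2[C@](C)(CO[Si](c3ccccc3)(c3ccccc3)C(C)(C)C)CCC[C@]12C | intermediate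
29 | allylic diazene (14R,14′S), N trans to the C14 substituent | C=C1CC[C@H]2[C@](C)(CO[Si](c3ccccc3)(c3ccccc3)C(C)(C)C)CCC[C@]2(C)[C@H]1C/C=C(\C)[C@H]1CC[C@H](N=N)C(C)=C1C[C@H]1C(=C)CC[C@H]2[C@](C)(CO[Si](c3ccccc3)(c3ccccc3)C(C)(C)C)CCC[C@]12C | intermediate
30 | bis-TBDPS ether of the target (12E,14S,12′S) | C=C1CC[C@H]2[C@](C)(CO[Si](c3ccccc3)(c3ccccc3)C(C)(C)C)CCC[C@]2(C)[C@H]1C/C=C(\C)[C@H]1CCC=C(C)[C@H]1C[C@H]1C(=C)CC[C@H]2[C@](C)(CO[Si](c3ccccc3)(c3ccccc3)C(C)(C)C)CCC[C@]12C | intermediate
31 | CNP0194625.1 | C=C1CC[C@H]2[C@](C)(CO)CCC[C@]2(C)[C@H]1C/C=C(\C)[C@H]1CCC=C(C)[C@H]1C[C@H]1C(=C)CC[C@H]2[C@](C)(CO)CCC[C@]12C | target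

**Step count and risks**

Total step count: 18. Longest linear sequence: 16 steps (steps 1–7 and 10–18); the alkyne branch (steps 8 and 9) joins at step 15.

Steps most likely to fail:

Step 15 (proposed new method). The risks are incomplete catalyst control of the C14 configuration or coupling at the α-terminus, β-hydride loss from the allylnickel species followed by aromatisation of ring C, and incomplete regiocontrol (or competing alkene hydrozirconation) while the alkenyl metal is formed. The fallback sets out from the alkenylzirconocene 25 (made from 14 as in step 15) and 24 and comes back at 27. Transmetalation of 25 with Bu3SnCl should give the (E)-alkenylstannane F1. A Stille allyl–alkenyl coupling with 24 (Pd2(dba)3, AsPh3, N-methylpyrrolidone, 50 °C) is a known reaction type but is without stereocontrol at C14, so it should give 27 together with its C14 epimer F2. The decalins make these diastereomers, which are to be separated by chromatography before step 16.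

Step 14. The risks are bromination through the cross-conjugated dienol ether isomer (at C15′) or at C11′, and loss of HBr from the product with aromatisation on storage. The fallback sets out from 19 (and the alkyllithium 20 from 18) and comes back at 24. Kinetic α′-deprotonation of 19 (LDA, THF, −78 °C) and oxidation with 3-phenyl-2-(phenylsulfonyl)oxaziridine should give 3-ethoxy-6-hydroxy-2-methylcyclohex-2-en-1-one F3, which is silylated (Et3SiCl, imidazole) to the triethylsilyl ether F4. Addition of 20 gives the lithium alkoxide adduct F5, and aqueous HCl effects carbonyl transposition and desilylation to the 14-hydroxy enone F6 (both C14 epimers), which can be stored. An Appel reaction (CBr4, PPh3, CH2Cl2, 0 °C) immediately before the coupling then gives 24 with the halogen placed unambiguously at C14.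

Step 17. The risk is slow Mitsunobu displacement at the hindered secondary allylic carbinol, with elimination to a ring diene or SN2′ attack eroding the transfer of configuration to C12′. The fallback sets out from 27 and comes back at 30. Copper hydride 1,4-reduction ([(Ph3P)CuH]6 cat., PhMe2SiH, toluene) should add hydride to C12′ anti to the C14 substituent and give the silyl enol ether F7. MeLi releases the lithium enolate F8, which PhNTf2 traps as the enol triflate F9. Palladium-catalysed formate reduction (Pd(OAc)2, PPh3, HCO2H, Bu3N, DMF, 60 °C) then replaces the triflate by hydrogen and leaves C13′=C14′, giving 30.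

**Further compounds**

F1 | step 15 | (E)-alkenylstannane, tributylstannyl on C13 | C=C1CC[C@H]2[C@](C)(CO[Si](c3ccccc3)(c3ccccc3)C(C)(C)C)CCC[C@]2(C)[C@H]1C/C=C(\C)[Sn](CCCC)(CCCC)CCCC
F2 | step 15 | C14 epimer of 27 (14S) | C=C1CC[C@H]2[C@](C)(CO[Si](c3ccccc3)(c3ccccc3)C(C)(C)C)CCC[C@]2(C)[C@H]1C/C=C(\C)[C@@H]1CCC(=O)C(C)=C1C[C@H]1C(=C)CC[C@H]2[C@](C)(CO[Si](c3ccccc3)(c3ccccc3)C(C)(C)C)CCC[C@]12C
F3 | step 14 | 3-ethoxy-6-hydroxy-2-methylcyclohex-2-en-1-one (racemic) | CCOC1=C(C)C(=O)C(O)CC1
F4 | step 14 | 3-ethoxy-2-methyl-6-(triethylsilyloxy)cyclohex-2-en-1-one (racemic) | CCOC1=C(C)C(=O)C(O[Si](CC)(CC)CC)CC1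
F5 | step 14 | lithium alkoxide adduct of 20 and F4 | CCOC1=C(C)C(O[Li])(C[C@H]2C(=C)CC[C@H]3[C@](C)(CO[Si](c4ccccc4)(c4ccccc4)C(C)(C)C)CCC[C@]23C)C(O[Si](CC)(CC)CC)CC1
F6 | step 14 | 14-hydroxy enone (both C14 epimers) | CC1=C(C[C@H]2C(=C)CC[C@H]3[C@](C)(CO[Si](c4ccccc4)(c4ccccc4)C(C)(C)C)CCC[C@]23C)C(O)CCC1=O
F7 | step 17 | dimethylphenylsilyl enol ether (C13′=C14′–OSi, 12′S,14S) | C=C1CC[C@H]2[C@](C)(CO[Si](c3ccccc3)(c3ccccc3)C(C)(C)C)CCC[C@]2(C)[C@H]1C/C=C(\C)[C@H]1CCC(O[Si](C)(C)c2ccccc2)=C(C)[C@H]1C[C@H]1C(=C)CC[C@H]2[C@](C)(CO[Si](c3ccccc3)(c3ccccc3)C(C)(C)C)CCC[C@]12C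
F8 | step 17 | lithium enolate (C13′=C14′–OLi) | C=C1CC[C@H]2[C@](C)(CO[Si](c3ccccc3)(c3ccccc3)C(C)(C)C)CCC[C@]2(C)[C@H]1C/C=C(\C)[C@H]1CCC(O[Li])=C(C)[C@H]1C[C@H]1C(=C)CC[C@H]2[C@](C)(CO[Si](c3ccccc3)(c3ccccc3)C(C)(C)C)CCC[C@]12C
F9 | step 17 | enol triflate (C13′=C14′–OTf) | C=C1CC[C@H]2[C@](C)(CO[Si](c3ccccc3)(c3ccccc3)C(C)(C)C)CCC[C@]2(C)[C@H]1C/C=C(\C)[C@H]1CCC(OS(=O)(=O)C(F)(F)F)=C(C)[C@H]1C[C@H]1C(=C)CC[C@H]2[C@](C)(CO[Si](c3ccccc3)(c3ccccc3)C(C)(C)C)CCC[C@]12C
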